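Time works unevenly in a dosed flask: in the early minutes the nucleophile has barely arrived. Here the electrophile meets a steady feed of nucleophile and a protic impurity that is there from the start. You want the part of the electrophile that has reacted at the end.

common to all: electrophile 47 mM

| flask | nucleophile | protic impurity | remark | time |
|---|---|---|---|---|
| elm | 45 mM (fed, over 10 min) | 47 mM | run made earlier |  |
| birch | 120 mM (fed, over 10 min) | 47 mM | run made earlier |  |
| Sunday's | 70.0 mM (fed, over 10 min) | 47.0 mM |  | 10 min |
| Thursday's | 110 mM (fed, over 10 min) | 47.0 mM |  | 10 min |
| Friday's | 160 mM (fed, over 10 min) | 47.0 mM |  | 10 min |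

- elm (time / min: electrophile / %, target / %): 1.33: 94.2, 1.0; 2.50: 89.4, 2.3; 4.00: 82.5, 5.3; 5.00: 77.8, 6.7; 6.00: 73.3, 9.4; 8.00: 63.0, 14.3
- birch (time / min: electrophile / %, target / %): 0.500: 97.7, 0; 1.33: 92.9, 1.1; 2.50: 85.4, 5.4; 4.00: 75.0, 12.7; 5.00: 68.6, 17.0; 8.00: 45.2, 33.9

(each reading ± 0.5 percentage points)

- part of the electrophile that has reacted at the end, Sunday's
- part of the electrophile that has reacted at the end, Thursday's
- part of the electrophile that has reacted at the end, Friday's
- what raising the concentration of nucleophile from its lowest to its highest value here does to the part of the electrophile that has reacted (changes below 5 percentage points count as none) (it falls / it rises / no change)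

A bench rule helps: replace the ramp by its mean. The amount fed rises steadily from nothing to a charge c, so it averages half of c over the feed. So treat the electrophile as pseudo-first-order with one mean rate, λ = h + k·c/2, and the fraction left at the end of the feed, after time T, is exp(−λT). Here h is a loss that ignores the feed, and k is the rate per mM of nucleophile.

Take the logarithm of what is left at 8.00 min. Elm gives 0.462 and birch gives 0.794. The difference belongs to the extra charge. Up to time t the mean nucleophile is c·t/(2·T), with T the feed time. That gives the mean-feed constant k = 0.00138 mM⁻¹ min⁻¹, and h = 0.0329 min⁻¹.

Now check the error of the mean. For birch at 5.00 min the rule leaves 69.0%, the reading is 68.6%, and the scatter is 0.5 percentage points.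

The border is the ratio t/T, here 1.00. Past one the ramp has stopped, and the mean no longer follows it. The asked flasks stop on that border. My reckoning gives 55.6% for Sunday's, 66.4% for Thursday's and 76.2% for Friday's.

The forecast stands higher: 84%, 93%, 97.5%. Its trend: it rises. It differs from mine in the clock, which it reads “as a hold after the 10-minute feed, so 20 minutes total”.

The flask gives 53.1%, 64.0%, 74.6%. The trend: it rises, by 21 points.

    nucleophile + acid set free ⇌ protonated nucleophile, settled at all times (K = 30000 M⁻¹)
    electrophile + protic impurity → quenched substrate (k = 0.0135 M⁻¹ s⁻¹)
    electrophile + nucleophile → acid set free + target (k = 0.0299 M⁻¹ s⁻¹)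

The asked time is the end of the feed, with no hold behind it. Friday's flask reacts further than Sunday's because of its larger nucleophile charge: Friday's stands at 74.6%, and with Sunday's charge it stands at 53.1%, a gap of 21 points. Now take Sunday's flask with 120 mM of nucleophile. With k = 0.00138 mM⁻¹ min⁻¹, the mean rate is 0.116 min⁻¹, so you expect 68.6% reacted. The computed flask gives 66.4%.

(The data are calculated with constants of no real substance; the scatter is artificial.)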